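**Plan**
- Retrosynthesis: the C15 alcohol is unmasked last from its acetate, and the C7 acetate comes from a free cis-7β,8β-diol. The C7–C8 bond of ring B is then cut as a pinacol bond, giving a monocyclic 7,8-seco keto aldehyde (C7 aldehyde, C8 methyl ketone) on intact ring A.
- That keto aldehyde is the ozonolysis product of (13E)-labda-7,13-dien-15-yl acetate, which is traced through exocyclic-alkene isomerization, 8-acetate elimination and a 1,3-acetate shift to (−)-sclareol.
- Enabling feature: C7 (oxygen-bearing CH) and C8 (oxygen-bearing quaternary carbon carrying the C17 methyl) of ring B are adjacent carbinol carbons, i.e. two carbonyl carbons of like polarity that a ketyl coupling can unite. Their arms (C6 on C5, C9 on C10) sit trans-diequatorial on ring A beside the axial C10 methyl.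
- Forward order: ring A and the side chain are carried from sclareol; the original ring B is opened and then re-formed as the only ring closure of the route (step 6).
- Stereochemistry: C5, C9 and C10 come from sclareol; 13E from the chair-like palladium-bound acetoxonium of the acetate shift; C7 and C8 are set together in the key step (equatorial C17 methyl, samarium chelation), giving the β,β-diol that α-face osmylation of the Δ7 alkene cannot give.

Key step: step 6

Remark: the target is read as the normal-series labdane (5S,7S,8R,9R,10S,13E)-7-acetoxylabd-13-ene-8,15-diol (7β-OAc, 8β-OH, 8α-CH3); it shares C5, C9 and C10 with (−)-sclareol and is epimeric with it at C8.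

**Step 1**
Reactants: 1 (−)-sclareol
Product: 2 sclareol diacetate
Conditions: AcCl, PhNMe2, CH2Cl2, 0 °C → rt
Reagents that add atoms: acetyl chloride, CC(=O)Cl
Why: Exhaustive O-acylation of the two hindered tertiary alcohols with AcCl and a weak aniline base, the standard non-eliminating esterification of tertiary terpene alcohols; no stereocenter is touched.

**Step 2**
Reactants: 2 sclareol diacetate
Product: 3 (13E)-labd-13-ene-8α,15-diyl diacetate
Conditions: PdCl2(MeCN)2 (5 mol %), THF, rt
Reagents that add atoms: none
Why: Divalent-palladium-catalysed 1,3-acyloxy shift ([3,3] cyclization-induced rearrangement through a six-membered acetoxonium bound to palladium) moves the tertiary allylic acetate to the primary terminus, and the long chain on C13 takes the equatorial site of the chair intermediate so that the 13E alkene should predominate; the 8-acetate is inert.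

**Step 3**
Reactants: 3 (13E)-labd-13-ene-8α,15-diyl diacetate
Product: 4 (13E)-labda-8(17),13-dien-15-yl acetate
Conditions: NaHCO3, DMSO, 150 °C
Reagents that add atoms: none
Why: Thermal syn-elimination (ester pyrolysis) of the tertiary equatorial 8α-acetate, which reaches the C17 methyl hydrogens most easily, should give mainly the exocyclic alkene together with some Δ7 isomer 5 (the product of step 4, so the mixture is carried on) and little Δ8(9) isomer, while the primary allylic acetate has no β-hydrogen on sp3 carbon and stays.

**Step 4**
Reactants: 4 (13E)-labda-8(17),13-dien-15-yl acetate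
Product: 5 (13E)-labda-7,13-dien-15-yl acetate
Conditions: Co(salen)Cl (salen = N,N'-bis(3,5-di-tert-butylsalicylidene)cyclohexane-1,2-diaminate; 3 mol %), PhSiH3 (6 mol %), benzene, rt
Reagents that add atoms: none
Why: Cobalt-hydride hydrogen-atom-transfer isomerization of a 1,1-disubstituted alkene by one position: H adds to C17 to give the tertiary C8 radical, and the bulky divalent cobalt complex should take hydrogen back from the open C7 methylene and not from the shielded tertiary C9–H, while trisubstituted alkenes (the Δ7 product and Δ13) are not turned over by this catalyst.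

**Step 5**
Reactants: 5 (13E)-labda-7,13-dien-15-yl acetate
Product: 7 (13E)-15-acetoxy-8-oxo-7,8-secolabd-13-en-7-al, via secondary ozonide 6 (not isolated)
Conditions: O3 (1.0 equiv, titrated CH2Cl2 solution), CH2Cl2, −78 °C; then PPh3, −78 °C → rt; pentane trituration, short silica pad, used at once
Reagents that add atoms: ozone, [O-][O+]=O
Why: Ozonolysis with reductive work-up, in which electrophilic ozone should attack the electron-richer ring alkene because the Δ13 alkene is deactivated by its allylic acetoxy group (the selectivity known for geranyl acetate); the neutral work-up leaves C9, now α to the ketone, unepimerized.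

**Step 6**
Reactants: 7 (13E)-15-acetoxy-8-oxo-7,8-secolabd-13-en-7-al
Product: 9 (13E)-7β,8β-dihydroxylabd-13-en-15-yl acetate, via bis(diiodosamarium) 7β,8β-diolate 8 (not isolated)
Conditions: SmI2 (2.5 equiv), THF, slow addition of 7 at high dilution, −78 °C → rt; then sat. aq. NH4Cl
Reagents that add atoms: none
Why: SmI2 reduces the aldehyde to a samarium ketyl at C7, which adds to the samarium-bound C8 ketone, and the second equivalent reduces the resulting oxygen radical to give chelated diolate 8. The closest known reaction type is the SmI2 pinacol cyclization of 1,6-keto aldehydes to cis-cyclohexane-1,2-diols. Ring B closes in a 6-exo-trig mode through a chair transition state that is trans-fused to ring A, because the C6 and C9 arms are trans-diequatorial on ring A. At C8 the C17 methyl takes the equatorial site to avoid a syn-diaxial clash with the axial C10 methyl, which places O8 axial (β). At C7 trivalent samarium bridges both oxygens and forces the cis arrangement, so O7 is equatorial (β). The step needs chemoselectivity over the allylic acetate and the Δ13 alkene and freedom from aldol closure or C9 epimerization, which the absence of HMPA and base, the low temperature and the far easier reduction of the aldehyde should secure.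

**Step 7**
Reactants: 9 (13E)-7β,8β-dihydroxylabd-13-en-15-yl acetate
Product: 10 (13E)-8β-hydroxylabd-13-ene-7β,15-diyl diacetate
Conditions: Ac2O, pyridine, DMAP (cat.), CH2Cl2, 0 °C → rt
Reagents that add atoms: acetic anhydride, CC(=O)OC(C)=O
Why: DMAP-catalysed acylation of the equatorial secondary 7β-hydroxyl, while the axial tertiary 8β-hydroxyl, syn-diaxial to the C10 methyl, should not be acylated under these conditions.

**Step 8**
Reactants: 10 (13E)-8β-hydroxylabd-13-ene-7β,15-diyl diacetate
Product: 11 (13E)-7β-acetoxylabd-13-ene-8β,15-diol
Conditions: immobilized Candida antarctica lipase B, n-BuOH (10 equiv), MTBE, 30 °C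
Reagents that add atoms: none
Why: Lipase-catalysed alcoholysis should be selective for the unhindered primary allylic acetate at the chain end, since the ring acetate beside the quaternary carbinol does not fit the active site, and the neutral medium excludes acyl migration to O8.

**Compound list**
1 | (−)-sclareol, (13R)-labd-14-ene-8α,13-diol | C1C[C@H]2C(C)(C)CCC[C@]2(C)[C@@H](CC[C@@](C)(O)C=C)[C@]1(C)O | starting material
2 | sclareol diacetate, (13R)-labd-14-ene-8α,13-diyl diacetate | C1C[C@H]2C(C)(C)CCC[C@]2(C)[C@@H](CC[C@@](C)(OC(C)=O)C=C)[C@]1(C)OC(C)=O | intermediate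
3 | (13E)-labd-13-ene-8α,15-diyl diacetate | C1C[C@H]2C(C)(C)CCC[C@]2(C)[C@@H](CC/C(C)=C/COC(C)=O)[C@]1(C)OC(C)=O | intermediate
4 | (13E)-labda-8(17),13-dien-15-yl acetate (exocyclic C8=C17 alkene) | C1C[C@H]2C(C)(C)CCC[C@]2(C)[C@@H](CC/C(C)=C/COC(C)=O)C1=C | intermediate
5 | (13E)-labda-7,13-dien-15-yl acetate (ring C7=C8 alkene) | CC1=CC[C@H]2C(C)(C)CCC[C@]2(C)[C@H]1CC/C(C)=C/COC(C)=O | intermediate
6 | secondary ozonide of 5 (1,2,4-trioxolane spanning C7 and C8; configuration at the two trioxolane carbons not defined) | CC12OOC(O1)C[C@H]3C(C)(C)CCC[C@]3(C)[C@H]2CC/C(C)=C/COC(C)=O | intermediate (not isolated)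
7 | (13E)-15-acetoxy-8-oxo-7,8-secolabd-13-en-7-al (ring A with CH2CHO on C5 and, on C10, the CH bearing acetyl and the side chain) | O=CC[C@H]1C(C)(C)CCC[C@]1(C)[C@@H](CC/C(C)=C/COC(C)=O)C(C)=O | intermediate
8 | bis(diiodosamarium) 7β,8β-diolate of 9 (chelated in solution) | I[Sm](I)O[C@H]1C[C@H]2C(C)(C)CCC[C@]2(C)[C@@H](CC/C(C)=C/COC(C)=O)[C@@]1(C)O[Sm](I)I | intermediate (not isolated)
9 | (13E)-7β,8β-dihydroxylabd-13-en-15-yl acetate | O[C@H]1C[C@H]2C(C)(C)CCC[C@]2(C)[C@@H](CC/C(C)=C/COC(C)=O)[C@@]1(C)O | intermediate
10 | (13E)-8β-hydroxylabd-13-ene-7β,15-diyl diacetate | CC(=O)O[C@H]1C[C@H]2C(C)(C)CCC[C@]2(C)[C@@H](CC/C(C)=C/COC(C)=O)[C@@]1(C)O | intermediate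
11 | (13E)-7β-acetoxylabd-13-ene-8β,15-diol | CC(=O)O[C@H]1C[C@H]2C(C)(C)CCC[C@]2(C)[C@@H](CC/C(C)=C/CO)[C@@]1(C)O | target

Total step count: 8
Longest linear sequence: 8 steps (fully linear from 1)

**Steps most likely to fail**

Step 4. The hydrogen back-transfer may lose site selectivity (removal at C9 giving the Δ8(9) alkene), the C8 radical may cyclize onto the side-chain alkene, or the 13E geometry may scramble. The fallback replaces isomerization by oxygenation and reductive transposition. It sets out from 4: allylic oxidation (SeO2 cat., t-BuOOH, CH2Cl2; ene reaction then [2,3]-shift, the acetoxy-deactivated Δ13 alkene being spared) should give (13E)-7α-hydroxylabda-8(17),13-dien-15-yl acetate F1. Mitsunobu displacement with 2-nitrobenzenesulfonylhydrazide (PPh3, DEAD, THF, −30 °C) should give the 7β-sulfonylhydrazine F2. On warming, F2 loses the sulfinic acid to give the allylic diazene F3, which expels N2 in a retro-ene reaction that places hydrogen on C17 and the double bond at C7=C8. The fallback comes back to the route at 5.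

Step 5. Ozone may discriminate poorly between the two trisubstituted alkenes, or over-oxidation may occur. The fallback separates oxidation from cleavage. It sets out from 5: OsO4 (cat.), NMO, acetone/H2O should give the α-face cis-diol (13E)-7α,8α-dihydroxylabd-13-en-15-yl acetate F4, which can be purified from any side-chain diol. Glycol cleavage (NaIO4, THF/H2O, rt) then comes back to the route at 7.

Step 6. The coupling may lose chelation control (trans-diol), or simple aldehyde reduction, intermolecular coupling or aldol closure with C9 epimerization may compete. The fallback forms the same C7–C8 bond by polar umpolung. It sets out from 7: a carbene-catalysed intramolecular crossed benzoin reaction (3-benzyl-5-(2-hydroxyethyl)-4-methylthiazolium chloride 20 mol %, DBU, t-BuOH, 40 °C) should give (13E)-8β-hydroxy-7-oxolabd-13-en-15-yl acetate F5, with the C17 methyl again equatorial. Axial hydride delivery (NaBH4, MeOH, −20 °C) should then give the equatorial 7β-alcohol, coming back to the route at 9.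

**Further compounds**
F1 | step 4 | (13E)-7α-hydroxylabda-8(17),13-dien-15-yl acetate | O[C@@H]1C[C@H]2C(C)(C)CCC[C@]2(C)[C@@H](CC/C(C)=C/COC(C)=O)C1=C
F2 | step 4 | (13E)-7β-[1-(2-nitrobenzenesulfonyl)hydrazinyl]labda-8(17),13-dien-15-yl acetate | NN([C@H]1C[C@H]2C(C)(C)CCC[C@]2(C)[C@@H](CC/C(C)=C/COC(C)=O)C1=C)S(=O)(=O)c1ccccc1[N+](=O)[O-]
F3 | step 4 | (13E)-7β-diazenyllabda-8(17),13-dien-15-yl acetate | N=N[C@H]1C[C@H]2C(C)(C)CCC[C@]2(C)[C@@H](CC/C(C)=C/COC(C)=O)C1=C
F4 | step 5 | (13E)-7α,8α-dihydroxylabd-13-en-15-yl acetate | O[C@@H]1C[C@H]2C(C)(C)CCC[C@]2(C)[C@@H](CC/C(C)=C/COC(C)=O)[C@]1(C)O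
F5 | step 6 | (13E)-8β-hydroxy-7-oxolabd-13-en-15-yl acetate | O=C1C[C@H]2C(C)(C)CCC[C@]2(C)[C@@H](CC/C(C)=C/COC(C)=O)[C@@]1(C)O
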